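The numbers in the tables were computed with made-up constants; the scatter is artificial.

The day is our unit for this flask, the violet recipe carried on to 2.5 d, and we count in it how often target can hand half of itself to isomer of the product.

| setting | violet | blue | flask |
|---|---|---|---|
| starting material | 0.050 M | 0.025 M | 0.050 M |
| protic impurity | 0.050 M | 0.050 M | 0.0500 M |
| remark | the very flask that is asked about, followed so far | run made earlier |  |
| time |  |  | 2.5 d |

violet run (percent of the starting material charged)

| time / h | target / % | isomer of the product / % |
|---|---|---|
| 2.50 | 4.9 | 1.0 |
| 6.00 | 10.9 | 0 |
| 12.0 | 17.4 | 3.8 |
| 20.0 | 18.2 | 6.8 |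

blue run (percent of the starting material charged)

| time / d | target / % | isomer of the product / % |
|---|---|---|
| 0.625 | 20.8 | 4.8 |
| 1.25 | 22.5 | 8.2 |
| 2.08 | 19.3 | 15.7 |
| 2.50 | 18.4 | 18.0 |

(standard deviation of a reading: 1 percentage point)

- ratio of target to isomer of the product at 30 min
- ratio of target to isomer of the product at 5.0 h
- ratio of target to isomer of the product at 2.5 d



1. In the blue run, isomer rises from 8.2% to 18.0% between 1.25 d and 2.50 d while target reads between 22.5% and 18.4%. If target feeds that rise, target drains at 0.383 /d, so it loses half of itself in 1.81 d, our drain half-life, which holds no charge in it.

2. In the consecutive extreme, target rises in a straight line and isomer comes from target, so the ratio is two over drain rate times time: 250 at 30 min and 25.0 at 5.0 h.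

3. In the parallel extreme, both leave starting material at a fixed selectivity factor, and the ratio stays flat. By 0.625 d, the blue run has drained about 2.49% of the charge; moving that back from isomer to target gives 10.1.

4. We take the violet flask to lie between the extremes, with both routes open, so the isomer adds and the reciprocals of the ratios add. The parallel term is larger than the drain term at 30 min, and we expect 9.70, then 7.19 at 5.0 h.

5. At 2.5 d the straight line fails, with 1.38 half-lives counted, but the blue run has the same count at that time, so we take its 1.02.

The forecast gave 5.5, 4.5 and 1, below us early and level at the end, holding of the isomer: “This favours a parallel leak from starting material rather than a purely sequential route”.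

The flask gives 11.3, 7.93 and 1.00.

    2 starting material → homo dimer B (k = 0.00130 /M/h)
    2 starting material → homo dimer A (k = 0.950 /M/h)
    starting material + protic impurity → quenched substrate (k = 0.110 /M/h)
    starting material ⇌ isomer of the product (K = 3.80, k = 0.00270 /h)
    starting material ⇌ target (K = 1.20, k = 0.0320 /h)
    target ⇌ isomer of the product (k = 0.0120 /h)

At 30 min, 0.0115 of a drain half-life into this flask, the largest single effect on the ratio is the conversion of starting material into isomer, both ways: the run without that conversion stands at 329, not 11.3. In a neighbour flask with 0.20 M of starting material and the other charges and the time held, our half-life of 1.81 d holds no charge, so the count stays 1.38 and we expect a ratio near 1.02; that neighbour computes to 0.877.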